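Readings and results come from a simulation for substances that don't exist; scatter was added.

**Two flasks.** Sunday's flask held half the starting material of Thursday's and less precatalyst, yet one rule fits both. In the steps proposed, precatalyst gives catalyst, catalyst turns starting material into product, and product may leave as crystals, which count as product. Call the dose the natural log of one over the fraction of starting material left. At 5.00 h Thursday's dose is 0.168 and Sunday's 0.126, a ratio of 1.33, while their precatalyst charges stand at 1.40. So in these two runs the dose follows the precatalyst charge and not the amount of starting material: pseudo-first-order decay at a given catalyst level.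

| flask | starting material | precatalyst | temperature | remark | time |
|---|---|---|---|---|---|
| Thursday's | 0.30 M | 0.42 mM | 48 °C | run made earlier |  |
| Monday's | 0.30 M | 0.66 mM | 75 °C | run made earlier |  |
| Sunday's | 0.15 M | 0.30 mM | 48 °C | run made earlier |  |
| maple | 0.30 M | 0.30 mM |  | at 85 °C until 40 min, from then on at 35 °C | 3.0 h |
| ash | 0.30 M | 0.30 mM | 60 °C |  | 3.0 h |
| birch | 0.30 M | 0.30 mM | 85 °C |  | 3.0 h |
| elm | 0.30 M | 0.30 mM | 35 °C |  | 3.0 h |

Thursday's run (percent of the starting material charged)

| time / h | product / % | starting material / % |
|---|---|---|
| 0.833 | 0.4 | 99.3 |
| 1.50 | 1.4 | 98.6 |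
| 2.50 | 4.4 | 95.0 |
| 4.00 | 11.1 | 89.4 |
| 5.00 | 15.7 | 84.5 |

Monday's run (percent of the starting material charged)

| time / min | product / % | starting material / % |
|---|---|---|
| 8.00 | 3.5 | 96.8 |
| 10.0 | 3.8 | 95.7 |
| 15.0 | 8.4 | 91.6 |
| 25.0 | 20.2 | 80.1 |
| 40.0 | 41.1 | 60.3 |
| 60.0 | 64.4 | 35.6 |
| 80.0 | 81.0 | 19.4 |

Sunday's run (percent of the starting material charged)

| time / h | product / % | starting material / % |
|---|---|---|
| 0.417 | 0.1 | 100.5 |
| 1.50 | 1.5 | 98.8 |
| 2.50 | 3.5 | 97.2 |
| 4.00 | 6.9 | 93.3 |
| 5.00 | 10.4 | 88.2 |

(standard deviation of a reading: 0.5 percentage points)

- what is said of product includes crystals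
- crystals is a solid; its amount is given per volume of the solution
- the earlier runs were read with a standard deviation of 0.5 percentage points
- steps that have been proposed: starting material + catalyst -> catalyst + product; crystals <-> product; precatalyst -> catalyst

- the best flask by amount of product, in percent of the starting material charged; "all alike" if 1.5 percentage points covers them all (maple / ash / birch / elm / all alike)
- amount of product at the end, in percent of the starting material charged, maple
- amount of product at the end, in percent of the starting material charged, ash
- amount of product at the end, in percent of the starting material charged, birch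
- amount of product at the end, in percent of the starting material charged, elm

**The lag.** But the dose doesn't grow in step with time: when Thursday's time doubled, its dose rose 3.28-fold. We read that as catalyst arriving slowly and replace the rising curve by its mean: full strength after a lag. Monday's flask gains 1.82 h⁻¹ of dose at the end, more than the 1.58 h⁻¹ before. As read, the slope is still climbing, so as a full-strength slope it may read low. Traced back from the last reading, it gives a lag of 26.0 min.

**To birch.** Scaled to birch's charge, the slope is 0.828 h⁻¹. Early dose per charge over time squared is 121 times larger on Monday than on Thursday. Spread evenly per degree, that gives 5.90 from 75 °C to 85 °C. This covers release and turnover together, so we give each its square root, 2.43. Our estimate of birch's dose, the log of one over its fraction left, is then 5.68, which means 99.7 % product, since Monday's product and starting material sum to about the charge (81.0 % and 19.4 %).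

The even split is a guess. Put the whole warming on release instead, and the dose falls to 2.42, still 91.1 % product.

**The forecast.** Reading that the early curve “shows slow catalyst release”, the forecast names birch best, with maple 62 %, ash 30 %, birch 99.3 % and elm 0.3 %. Its birch stands a little below ours.

**The flasks.** Best is birch: maple 61.2 %, ash 30.3 %, birch 99.6 %, elm 0.340 %.

    starting material + catalyst → catalyst + product (k = 22.0 M⁻¹ min⁻¹, Ea = 66.0 kJ mol⁻¹)
    crystals ⇌ product, rate k2*(cs2 - [product]) while solid is left; crystals form when [product] > cs2 (solubility = 42.0 mM, k = 0.120 min⁻¹)
    precatalyst → catalyst (k = 0.00430 min⁻¹, Ea = 101 kJ mol⁻¹)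
    (constants at 60 °C)

**The neighbour.** Birch's 0.358 % of starting material at 3.00 h is a dose of 5.63, beside our 5.68. A neighbour flask repeats birch with 1.2 × 10⁻⁴ M of precatalyst, 40.0 % of birch's charge. Scaling our dose by that share gives 2.27, which leaves 10.3 %. The neighbour flask ends with 11 % of its starting material left.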